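**Strategy.** The side chain is cut between C2' and C3' (counted from ring carbon C2 of the 4-pyranone), an unfunctionalised bond between two primary sp3 carbons. One nickel-electrocatalysed, doubly decarboxylative cross-coupling unites a 3-(chromon-2-yl)propanoic acid with nonadecanoic acid, both activated in the flask as N-hydroxyphthalimide esters, expelling two CO2 and leaving the plain C20 chain. The step exploits the saturated C1'–C2' spacer on C2 of the pyranone ring: C2, C1', C2' and the traceless carboxyl carbon map onto succinic anhydride, which also builds the pyranone ring on a locally symmetric 3,5-dimethylphloroacetophenone. The C5 and C7 phenols travel as methyl ethers.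

Key step: step 4

Remark: the target contains no stereocentre and no other stereogenic element, so it is a single achiral compound and no step has to control configuration.

**Step 1**
Reactants: 1 2',4',6'-trihydroxyacetophenone (phloroacetophenone)
Product: 2 1-(2,4,6-trihydroxy-3,5-dimethylphenyl)ethanone
Conditions: NaOMe (3 equiv), MeI (2.2 equiv), MeOH, 0 °C → reflux; then aq. HCl
Reagents that add atoms: iodomethane, CI
Why: Nuclear C-methylation of a phloroglucinol (alkylation of a vinylogous enolate): the methoxide-generated polyanion should attack the soft electrophile at the two equivalent free ring carbons C3 and C5, each flanked by two oxygens, and rearomatise.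

**Step 2**
Reactants: 2 1-(2,4,6-trihydroxy-3,5-dimethylphenyl)ethanone
Product: 3 1-(2-hydroxy-4,6-dimethoxy-3,5-dimethylphenyl)ethanone
Conditions: Me2SO4 (2.1 equiv), K2CO3, acetone, reflux
Reagents that add atoms: dimethyl sulfate, COS(=O)(=O)OC
Why: Williamson ether synthesis: two equivalents of the hard electrophile should O-methylate the para hydroxyl and one ortho hydroxyl, while the remaining ortho hydroxyl is held in a hydrogen bond to the acetyl carbonyl and stays free for the later ring closure.

**Step 3**
Reactants: 3 1-(2-hydroxy-4,6-dimethoxy-3,5-dimethylphenyl)ethanone; 4 succinic anhydride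
Product: 6 3-(5,7-dimethoxy-6,8-dimethyl-4-oxo-4H-chromen-2-yl)propanoic acid, via open-chain diketo acid 5 (not isolated)
Conditions: LiHMDS (3.3 equiv), THF, −78 → −10 °C; 4, −78 °C → rt; aq. HCl; then H2SO4 (cat.), AcOH, 95 °C
Reagents that add atoms: none
Why: Claisen-type C-acylation of the lithium dianion (phenoxide plus methyl ketone enolate, the third equivalent of base absorbing the acidic 1,3-diketone) by the cyclic anhydride gives the 1,3-diketo acid, and acid-catalysed cyclodehydration through the only free phenol should close the 4-pyranone ring as in a Baker–Venkataraman-type chromone synthesis.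

**Step 4**
Reactants: 6 3-(5,7-dimethoxy-6,8-dimethyl-4-oxo-4H-chromen-2-yl)propanoic acid; 7 nonadecanoic acid; 8 N-hydroxyphthalimide
Product: 11 2-icosyl-5,7-dimethoxy-6,8-dimethyl-4H-chromen-4-one, via chromone NHPI ester 9 (not isolated), via nonadecanoate NHPI ester 10 (not isolated)
Conditions: 6 (1 equiv), 7 (3 equiv), 8 (4.2 equiv), DIC (4.2 equiv), DMAP (cat.), CH2Cl2, rt; filter, evaporate; then NiCl2·6H2O (20 mol %), 2,2':6',2''-terpyridine (20 mol %), LiCl, DMF, (+)Zn/(−)RVC, constant current, rt
Reagents that add atoms: none
Why: Carbodiimide esterification converts both acids into N-acyloxyphthalimides; at the cathode a reduced terpyridine–nickel species transfers an electron to each ester, which fragments to phthalimide anion, CO2 and a primary alkyl radical, and stepwise radical capture at nickel gives a dialkylnickel(III) that reductively eliminates the new C(sp3)–C(sp3) bond between the chromonyl-ethyl carbon and C1 of the octadecyl radical. The closest known reaction type is the nickel-electrocatalytic doubly decarboxylative coupling of two redox-active esters, a reductive cross-electrophile coupling whose best case is exactly this primary–primary pairing. No ring is closed and no stereocentre is created. The step needs cross- over homo-coupling, which should be secured by the three-fold excess of the cheap fatty ester and by the very different polarity of hexatriacontane, the product and the bis-chromone dimer. It also needs chemoselectivity: the esters accept electrons at about −1.3 V (SCE), well before the chromone enone, the sacrificial zinc anode keeps the electron-rich dimethoxyarene away from any oxidising electrode (the reason a classical anodic Kolbe coupling is not chosen), and the methyl ethers remove acidic phenol protons that could protonate alkylnickel intermediates.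

**Step 5**
Reactants: 11 2-icosyl-5,7-dimethoxy-6,8-dimethyl-4H-chromen-4-one
Product: 12 2-icosyl-5,7-dihydroxy-6,8-dimethyl-4H-chromen-4-one (target)
Conditions: BBr3 (6 equiv), CH2Cl2, −78 °C → rt; then MeOH/H2O
Reagents that add atoms: none
Why: Lewis-acid cleavage of aryl methyl ethers: BBr3 should coordinate each ether oxygen (C5 assisted by chelation to the C4 carbonyl, C7 twisted out of plane by its two ortho methyl groups) and bromide removes the methyl group by SN2, while the pyranone and the alkyl chain are inert and any acid-induced ring opening and reclosure on the symmetric A ring would be degenerate.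

**Compound list**
1 | 2',4',6'-trihydroxyacetophenone | CC(=O)c1c(O)cc(O)cc1O | starting material
2 | 1-(2,4,6-trihydroxy-3,5-dimethylphenyl)ethanone | CC(=O)c1c(O)c(C)c(O)c(C)c1O | intermediate
3 | 1-(2-hydroxy-4,6-dimethoxy-3,5-dimethylphenyl)ethanone | CC(=O)c1c(O)c(C)c(OC)c(C)c1OC | intermediate
4 | succinic anhydride | O=C1CCC(=O)O1 | starting material
5 | 6-(2-hydroxy-4,6-dimethoxy-3,5-dimethylphenyl)-4,6-dioxohexanoic acid | OC(=O)CCC(=O)CC(=O)c1c(O)c(C)c(OC)c(C)c1OC | intermediate
6 | 3-(5,7-dimethoxy-6,8-dimethyl-4-oxo-4H-chromen-2-yl)propanoic acid | OC(=O)CCc1cc(=O)c2c(OC)c(C)c(OC)c(C)c2o1 | intermediate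
7 | nonadecanoic acid | CCCCCCCCCCCCCCCCCCC(=O)O | starting material
8 | N-hydroxyphthalimide | ON1C(=O)c2ccccc2C1=O | starting material
9 | 1,3-dioxoisoindolin-2-yl 3-(5,7-dimethoxy-6,8-dimethyl-4-oxo-4H-chromen-2-yl)propanoate | O=C(CCc1cc(=O)c2c(OC)c(C)c(OC)c(C)c2o1)ON1C(=O)c2ccccc2C1=O | intermediate
10 | 1,3-dioxoisoindolin-2-yl nonadecanoate | CCCCCCCCCCCCCCCCCCC(=O)ON1C(=O)c2ccccc2C1=O | intermediate
11 | 2-icosyl-5,7-dimethoxy-6,8-dimethyl-4H-chromen-4-one | CCCCCCCCCCCCCCCCCCCCc1cc(=O)c2c(OC)c(C)c(OC)c(C)c2o1 | intermediate
12 | 2-icosyl-5,7-dihydroxy-6,8-dimethyl-4H-chromen-4-one | CCCCCCCCCCCCCCCCCCCCc1cc(=O)c2c(O)c(C)c(O)c(C)c2o1 | target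

**Total step count:** 5
**Longest linear sequence:** 5 steps (1 → 2 → 3 → 6 → 11 → 12)

**Steps most likely to fail**

Step 4. The two alkyl radicals may sort statistically, so that homodimerisation, simple hydrodecarboxylation, or β-hydride loss from the chromonyl-ethyl nickel species (towards the conjugated 2-vinyl chromone) erodes the cross-coupling. The fallback sets out from acid 6 and comes back at 11. It replaces the radical–radical sorting by a polar organometallic cross-coupling at the same bond. Acid 6 is converted into the NHPI ester 9 (8, DIC, DMAP cat., CH2Cl2), which is isolated this time. Ester 9 is then coupled with dioctadecylzinc F1, prepared from commercial octadecylmagnesium chloride and ZnCl2 (0.5 equiv) in THF, under NiCl2·glyme (20 mol %) and 4,4'-di-tert-butyl-2,2'-bipyridine (40 mol %) in THF/DMF at rt. This decarboxylative Negishi-type alkyl–alkyl coupling should give 11 directly.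

Step 3. O-acylation of the phenoxide, double acylation, or sluggish cyclodehydration of the crude diketo acid may divert the one-pot sequence. The fallback sets out from 3 and comes back at 6 by a stepwise Baker–Venkataraman route. Phenol 3 is O-acylated with methyl 4-chloro-4-oxobutanoate (Et3N, DMAP cat., CH2Cl2) to 2-acetyl-3,5-dimethoxy-4,6-dimethylphenyl methyl butanedioate F2. Treatment with KOt-Bu in THF should transfer the acyl group from oxygen to the ketone enolate carbon and give methyl 6-(2-hydroxy-4,6-dimethoxy-3,5-dimethylphenyl)-4,6-dioxohexanoate F3. Heating F3 in aqueous H2SO4/AcOH should close the pyranone ring and hydrolyse the methyl ester, giving 6.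

Step 1. Methylation may run on to the dearomatised gem-dimethyl cyclohexadienone, stop at the mono-methyl stage, or occur on oxygen, so that the wanted 3,5-dimethyl compound is a minor component. The fallback sets out from 1 and comes back at 2 by a Mannich–hydrogenolysis sequence that cannot over-alkylate. Compound 1 is treated with aqueous dimethylamine and formaldehyde in EtOH to give the bis-Mannich base 1-[3,5-bis((dimethylamino)methyl)-2,4,6-trihydroxyphenyl]ethanone F4. Hydrogenolysis of both benzylic C–N bonds (H2, Pd/C, AcOH/MeOH, 50 °C) should then deliver 2.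

**Further compounds**
F1 | step 4 | dioctadecylzinc | CCCCCCCCCCCCCCCCCC[Zn]CCCCCCCCCCCCCCCCCC
F2 | step 3 | 2-acetyl-3,5-dimethoxy-4,6-dimethylphenyl methyl butanedioate | COC(=O)CCC(=O)Oc1c(C)c(OC)c(C)c(OC)c1C(C)=O
F3 | step 3 | methyl 6-(2-hydroxy-4,6-dimethoxy-3,5-dimethylphenyl)-4,6-dioxohexanoate | COC(=O)CCC(=O)CC(=O)c1c(O)c(C)c(OC)c(C)c1OC
F4 | step 1 | 1-[3,5-bis((dimethylamino)methyl)-2,4,6-trihydroxyphenyl]ethanone | CC(=O)c1c(O)c(CN(C)C)c(O)c(CN(C)C)c1O
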